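**Strategy.** The route depends on cutting pyranone ring C of the apigenin half. In flavone ring A, C8a (bonded to O1) and C4a (bonded to the C4 carbonyl) are neighbours. C5, next to C4a, bears oxygen, and so does C7. A 3,5-dialkoxybenzyne that accepts a carboxylate oxygen and then its acyl group produces exactly this array. One operation therefore merges silyl triflate 7 with arylpropiolic acid 12, forming O1–C8a, C4–C4a and O1–C2 and closing ring C. Acid 12 already contains the diaryl ether and a syringaldehyde ring. Its formyl group is later exchanged for the phenol on which the (2S)-flavanone is built, through a chromone and an enantioselective aryl conjugate addition.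

Key step: step 6

Assumption: the pyridine-oxazoline palladium catalyst is taken to show the same facial preference on chromones as on cyclic enones, where the (S)-ligand gives (R)-products and the same spatial delivery means (R) at flavanone C2. (R)-t-BuPyOx is therefore specified for (2S), and the antipodal ligand would be used if a trial on 22 showed the opposite sense. Flavonoid numbering is used for both halves.

**Step 1**
Reactants: 1 3,5-bis(benzyloxy)phenol
Product: 2 3,5-bis(benzyloxy)phenyl isopropylcarbamate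
Conditions: i-PrNCO (1.5 equiv), Et3N (0.2 equiv), CH2Cl2, rt
Reagents that add atoms: isopropyl isocyanate, CC(C)N=C=O
Why: Base-catalysed addition of a phenol to an isocyanate (carbamoylation) installs a secondary carbamate that directs ortho-metalation and can later be removed under mild E1cB conditions.

**Step 2**
Reactants: 2 3,5-bis(benzyloxy)phenyl isopropylcarbamate
Product: 5 3,5-bis(benzyloxy)-2-(trimethylsilyl)phenyl isopropylcarbamate, via N-silyl carbamate 3 (not isolated), via bis-silyl carbamate 4 (not isolated)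
Conditions: TBSOTf (1.1 equiv), TMEDA, Et2O, 0 °C to rt; n-BuLi (2 equiv), TMEDA, −78 °C; TMSCl, −78 °C to rt; aq. NaHSO4
Reagents that add atoms: chlorotrimethylsilane, C[Si](C)(C)Cl; tert-butyldimethylsilyl triflate, CC(C)(C)[Si](C)(C)OS(=O)(=O)C(F)(F)F (its silyl group is held only by 3 and 4)
Why: This is a directed ortho-metalation in which transient N-silylation masks the N–H, the carbamate and the adjacent benzyloxy group together steer lithium to the carbon between them (both such carbons are equivalent by symmetry), n-BuLi/TMEDA at −78 °C is too mild to attack the benzylic CH2 groups, TMSCl traps the metalated position, and the acidic work-up removes the N-silyl group.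

**Step 3**
Reactants: 5 3,5-bis(benzyloxy)-2-(trimethylsilyl)phenyl isopropylcarbamate
Product: 7 3,5-bis(benzyloxy)-2-(trimethylsilyl)phenyl trifluoromethanesulfonate, via silylphenol 6 (not isolated)
Conditions: DBU (1.5 equiv), Et2NH (1.2 equiv), MeCN, 40 °C; then PhNTf2 (1.5 equiv), rt
Reagents that add atoms: N-phenylbis(trifluoromethanesulfonimide), O=S(=O)(N(c1ccccc1)S(=O)(=O)C(F)(F)F)C(F)(F)F
Why: DBU triggers E1cB loss of isopropyl isocyanate, Et2NH scavenges it as a urea, and the freed phenoxide is sulfonylated in the same pot, so this one-pot carbamate-to-triflate exchange never requires handling of the desilylation-prone silylphenol.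

**Step 4**
Reactants: 8 syringaldehyde; 9 1,4-diiodobenzene
Product: 10 4-(4-iodophenoxy)-3,5-dimethoxybenzaldehyde
Conditions: 9 (3 equiv), CuI (10 mol %), picolinic acid (20 mol %), K3PO4 (2 equiv), DMSO, 90 °C
Reagents that add atoms: none
Why: Ullmann-type O-arylation with the CuI/picolinic acid system suits doubly ortho-substituted phenols, the excess of symmetrical diiodide suppresses double arylation, and the product keeps an aryl iodide (not a bromide), which allows the next coupling to run cold.

**Step 5**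
Reactants: 10 4-(4-iodophenoxy)-3,5-dimethoxybenzaldehyde; 11 propiolic acid
Product: 12 3-[4-(4-formyl-2,6-dimethoxyphenoxy)phenyl]prop-2-ynoic acid
Conditions: 11 (1.3 equiv), PdCl2(PPh3)2 (5 mol %), dppb (10 mol %), DBU (2.5 equiv), DMSO, 25 °C; then 1 M HCl
Reagents that add atoms: none
Why: Copper-free Sonogashira coupling of an aryl iodide with the DBU salt of propiolic acid proceeds at room temperature, below the point at which arylpropiolates lose CO2, and the aldehyde is a spectator.

**Step 6**
Reactants: 7 3,5-bis(benzyloxy)-2-(trimethylsilyl)phenyl trifluoromethanesulfonate; 12 3-[4-(4-formyl-2,6-dimethoxyphenoxy)phenyl]prop-2-ynoic acid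
Product: 15 4-{4-[5,7-bis(benzyloxy)-4-oxo-4H-chromen-2-yl]phenoxy}-3,5-dimethoxybenzaldehyde, via benzyne 13 (not isolated), via hydroxyaryl ynone 14 (not isolated)
Conditions: 12 (1.2 equiv), CsF (4 equiv), THF (0.05 M), sealed tube, 100 °C
Reagents that add atoms: none
Why: Proposed new method: fluoride attacks silicon in 7 and expels triflate to give benzyne 13, the carboxylate of 12 adds through oxygen to the aryne carbon remote from the flanking benzyloxy group, the aryl anion so formed (next to that inductively withdrawing oxygen) attacks its own ester carbonyl through a four-membered transition state, and collapse moves the alkynoyl group to carbon and frees the phenoxide of ynone 14. The closest known reaction types are aryne insertion into the C–O bond of carboxylic acids, which gives ortho-hydroxyaryl ketones, and base-mediated cyclisation of ortho-hydroxyaryl ynones to flavones; running both in one flask on a functionalised arylpropiolic acid is the untested part. Ring C closes by 6-endo-dig oxa-Michael addition of the phenoxide oxygen to the ynone β-carbon, and the acid proton, held meanwhile on fluoride as bifluoride, ends on C3. No stereocentre is formed. Three selectivities are needed: the site of carboxylate addition (set by the distortion that the benzyloxy group beside the triple bond imposes on the aryne), acyl shift ahead of protonation of the aryl anion or of its attack on the alkyne terminus that would lead to a 4-arylcoumarin (favoured by the slim and strongly electrophilic alkynoyl carbonyl, slow aryne release from sparingly soluble CsF in hot THF, and bifluoride as the only proton source), and six- over five-membered closure (favoured by the aprotic basic medium). Acid 12 is taken in slight excess so that no benzyne remains to attack the aldehyde oxygen, and unreacted 12 is removed by a bicarbonate wash.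

**Step 7**
Reactants: 15 4-{4-[5,7-bis(benzyloxy)-4-oxo-4H-chromen-2-yl]phenoxy}-3,5-dimethoxybenzaldehyde
Product: 17 5,7-bis(benzyloxy)-2-[4-(4-hydroxy-2,6-dimethoxyphenoxy)phenyl]-4H-chromen-4-one, via aryl formate 16 (not isolated)
Conditions: mCPBA (1.5 equiv), CH2Cl2, rt to 40 °C; aq. NaHCO3 wash; then MeOH, Et3N (cat.), rt
Reagents that add atoms: mCPBA, O=C(OO)c1cccc(Cl)c1
Why: Baeyer–Villiger oxidation is the peracid counterpart of the Dakin reaction and is needed because no free ortho or para hydroxyl is present; the trioxygenated aryl group migrates in preference to hydride, the electron-poor pyranone double bond is inert to mCPBA, and the labile aryl formate is methanolysed under very mild base.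

**Step 8**
Reactants: 17 5,7-bis(benzyloxy)-2-[4-(4-hydroxy-2,6-dimethoxyphenoxy)phenyl]-4H-chromen-4-one
Product: 18 5,7-bis(benzyloxy)-2-[4-(4-hydroxy-3-iodo-2,6-dimethoxyphenoxy)phenyl]-4H-chromen-4-one
Conditions: NIS (1.0 equiv), CH2Cl2/MeCN, −20 °C to 0 °C, dark
Reagents that add atoms: N-iodosuccinimide, O=C1CCC(=O)N1I
Why: In this electrophilic aromatic iodination the free phloroglucinol-type phenol ring is by far the most nucleophilic arene (flavone ring A is deactivated by its carbonyl), its two open positions are equivalent, and one equivalent of NIS at low temperature limits double iodination.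

**Step 9**
Reactants: 18 5,7-bis(benzyloxy)-2-[4-(4-hydroxy-3-iodo-2,6-dimethoxyphenoxy)phenyl]-4H-chromen-4-one
Product: 20 2-[4-(3-acetyl-4-hydroxy-2,6-dimethoxyphenoxy)phenyl]-5,7-bis(benzyloxy)-4H-chromen-4-one, via enol ether 19 (not isolated)
Conditions: tributyl(1-ethoxyvinyl)stannane (1.5 equiv), PdCl2(PPh3)2 (5 mol %), 1,4-dioxane, 100 °C; then 1 M HCl, THF, rt
Reagents that add atoms: tributyl(1-ethoxyvinyl)stannane, C=C(OCC)[Sn](CCCC)(CCCC)CCCC; water, O
Why: Stille coupling with a masked acetyl anion followed by enol-ether hydrolysis places the acetyl group ortho to the phenol under neutral and then mildly acidic conditions that benzyl ethers tolerate, whereas the Lewis acids of a Fries or Friedel–Crafts acetylation would strip them, starting with the one peri to the flavone carbonyl.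

**Step 10**
Reactants: 20 2-[4-(3-acetyl-4-hydroxy-2,6-dimethoxyphenoxy)phenyl]-5,7-bis(benzyloxy)-4H-chromen-4-one
Product: 22 5,7-bis(benzyloxy)-2-{4-[(5,7-dimethoxy-4-oxo-4H-chromen-6-yl)oxy]phenyl}-4H-chromen-4-one, via enaminone 21 (not isolated)
Conditions: DMF-DMA (3 equiv), toluene, 95 °C; concentrate; then 1 M HCl, CH2Cl2, rt to 40 °C
Reagents that add atoms: N,N-dimethylformamide dimethyl acetal, COC(OC)N(C)C
Why: Enaminone formation followed by acid-induced addition–elimination by the ortho phenol is the standard route to 2,3-unsubstituted chromones, and because only one phenol is present the 5,6,7-oxygenation pattern is fixed unambiguously.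

**Step 11**
Reactants: 22 5,7-bis(benzyloxy)-2-{4-[(5,7-dimethoxy-4-oxo-4H-chromen-6-yl)oxy]phenyl}-4H-chromen-4-one; 23 4-(benzyloxy)phenylboronic acid
Product: 24 5,7-bis(benzyloxy)-2-[4-({(2S)-2-[4-(benzyloxy)phenyl]-5,7-dimethoxy-4-oxo-3,4-dihydro-2H-chromen-6-yl}oxy)phenyl]-4H-chromen-4-one
Conditions: 23 (2.5 equiv), Pd(OCOCF3)2 (10 mol %), (R)-t-BuPyOx [(R)-4-tert-butyl-2-(pyridin-2-yl)-4,5-dihydrooxazole] (12 mol %), NH4PF6 (30 mol %), H2O (5 equiv), ClCH2CH2Cl, 60 °C
Reagents that add atoms: none
Why: In this enantioselective palladium-catalysed conjugate addition of an arylboronic acid to a chromone, the cationic aryl complex of divalent palladium inserts the C2=C3 bond with the ligand tert-butyl group blocking one face, so the aryl group arrives on the face that makes C2 (S), while the flavone, whose β-carbon is fully substituted, stays untouched and the near-neutral medium does not open the new flavanone.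

**Step 12**
Reactants: 24 5,7-bis(benzyloxy)-2-[4-({(2S)-2-[4-(benzyloxy)phenyl]-5,7-dimethoxy-4-oxo-3,4-dihydro-2H-chromen-6-yl}oxy)phenyl]-4H-chromen-4-one
Product: 25 5,7-dihydroxy-2-[4-({(2S)-5-hydroxy-2-(4-hydroxyphenyl)-7-methoxy-4-oxo-3,4-dihydro-2H-chromen-6-yl}oxy)phenyl]-4H-chromen-4-one
Conditions: BCl3 (10 equiv), pentamethylbenzene (10 equiv), CH2Cl2, −78 °C to 0 °C; recool, MeOH/CHCl3 quench; purification without base
Reagents that add atoms: none
Why: In this Lewis-acid ether cleavage BCl3, with pentamethylbenzene as a non-basic benzyl-cation scavenger, removes the three aryl benzyl ethers at −78 °C and, on warming, the methyl ether peri to the flavanone carbonyl through a six-membered boron chelate, while the unchelated 7-methoxy group and the diaryl ether remain and the cold acidic medium avoids the base-induced ring opening that would racemise C2.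

**Compound list**
1 | 3,5-bis(benzyloxy)phenol | Oc1cc(OCc2ccccc2)cc(OCc2ccccc2)c1 | starting material
2 | 3,5-bis(benzyloxy)phenyl isopropylcarbamate | CC(C)NC(=O)Oc1cc(OCc2ccccc2)cc(OCc2ccccc2)c1 | intermediate
3 | 3,5-bis(benzyloxy)phenyl N-(tert-butyldimethylsilyl)-N-isopropylcarbamate | CC(C)N(C(=O)Oc1cc(OCc2ccccc2)cc(OCc2ccccc2)c1)[Si](C)(C)C(C)(C)C | intermediate
4 | 3,5-bis(benzyloxy)-2-(trimethylsilyl)phenyl N-(tert-butyldimethylsilyl)-N-isopropylcarbamate | CC(C)N(C(=O)Oc1cc(OCc2ccccc2)cc(OCc2ccccc2)c1[Si](C)(C)C)[Si](C)(C)C(C)(C)C | intermediate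
5 | 3,5-bis(benzyloxy)-2-(trimethylsilyl)phenyl isopropylcarbamate | CC(C)NC(=O)Oc1cc(OCc2ccccc2)cc(OCc2ccccc2)c1[Si](C)(C)C | intermediate
6 | 3,5-bis(benzyloxy)-2-(trimethylsilyl)phenol | Oc1cc(OCc2ccccc2)cc(OCc2ccccc2)c1[Si](C)(C)C | intermediate
7 | 3,5-bis(benzyloxy)-2-(trimethylsilyl)phenyl trifluoromethanesulfonate | C[Si](C)(C)c1c(OS(=O)(=O)C(F)(F)F)cc(OCc2ccccc2)cc1OCc1ccccc1 | intermediate
8 | syringaldehyde (4-hydroxy-3,5-dimethoxybenzaldehyde) | COc1cc(C=O)cc(OC)c1O | starting material
9 | 1,4-diiodobenzene | Ic1ccc(I)cc1 | starting material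
10 | 4-(4-iodophenoxy)-3,5-dimethoxybenzaldehyde | COc1cc(C=O)cc(OC)c1Oc1ccc(I)cc1 | intermediate
11 | propiolic acid | C#CC(=O)O | starting material
12 | 3-[4-(4-formyl-2,6-dimethoxyphenoxy)phenyl]prop-2-ynoic acid | OC(=O)C#Cc1ccc(Oc2c(OC)cc(C=O)cc2OC)cc1 | intermediate
13 | 3,5-bis(benzyloxy)benzyne | C1#CC(OCc2ccccc2)=CC(OCc2ccccc2)=C1 | intermediate
14 | 4-(4-{3-[2,4-bis(benzyloxy)-6-hydroxyphenyl]-3-oxoprop-1-yn-1-yl}phenoxy)-3,5-dimethoxybenzaldehyde | O=C(C#Cc1ccc(Oc2c(OC)cc(C=O)cc2OC)cc1)c1c(O)cc(OCc2ccccc2)cc1OCc1ccccc1 | intermediate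
15 | 4-{4-[5,7-bis(benzyloxy)-4-oxo-4H-chromen-2-yl]phenoxy}-3,5-dimethoxybenzaldehyde | O=Cc1cc(OC)c(Oc2ccc(-c3cc(=O)c4c(OCc5ccccc5)cc(OCc5ccccc5)cc4o3)cc2)c(OC)c1 | intermediate
16 | 4-{4-[5,7-bis(benzyloxy)-4-oxo-4H-chromen-2-yl]phenoxy}-3,5-dimethoxyphenyl formate | O=COc1cc(OC)c(Oc2ccc(-c3cc(=O)c4c(OCc5ccccc5)cc(OCc5ccccc5)cc4o3)cc2)c(OC)c1 | intermediate
17 | 5,7-bis(benzyloxy)-2-[4-(4-hydroxy-2,6-dimethoxyphenoxy)phenyl]-4H-chromen-4-one | Oc1cc(OC)c(Oc2ccc(-c3cc(=O)c4c(OCc5ccccc5)cc(OCc5ccccc5)cc4o3)cc2)c(OC)c1 | intermediate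
18 | 5,7-bis(benzyloxy)-2-[4-(4-hydroxy-3-iodo-2,6-dimethoxyphenoxy)phenyl]-4H-chromen-4-one | Oc1cc(OC)c(Oc2ccc(-c3cc(=O)c4c(OCc5ccccc5)cc(OCc5ccccc5)cc4o3)cc2)c(OC)c1I | intermediate
19 | 5,7-bis(benzyloxy)-2-{4-[3-(1-ethoxyvinyl)-4-hydroxy-2,6-dimethoxyphenoxy]phenyl}-4H-chromen-4-one | C=C(OCC)c1c(O)cc(OC)c(Oc2ccc(-c3cc(=O)c4c(OCc5ccccc5)cc(OCc5ccccc5)cc4o3)cc2)c1OC | intermediate
20 | 2-[4-(3-acetyl-4-hydroxy-2,6-dimethoxyphenoxy)phenyl]-5,7-bis(benzyloxy)-4H-chromen-4-one | CC(=O)c1c(O)cc(OC)c(Oc2ccc(-c3cc(=O)c4c(OCc5ccccc5)cc(OCc5ccccc5)cc4o3)cc2)c1OC | intermediate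
21 | 5,7-bis(benzyloxy)-2-(4-{3-[(E)-3-(dimethylamino)acryloyl]-4-hydroxy-2,6-dimethoxyphenoxy}phenyl)-4H-chromen-4-one | CN(C)/C=C/C(=O)c1c(O)cc(OC)c(Oc2ccc(-c3cc(=O)c4c(OCc5ccccc5)cc(OCc5ccccc5)cc4o3)cc2)c1OC | intermediate
22 | 5,7-bis(benzyloxy)-2-{4-[(5,7-dimethoxy-4-oxo-4H-chromen-6-yl)oxy]phenyl}-4H-chromen-4-one | COc1cc2occc(=O)c2c(OC)c1Oc1ccc(-c3cc(=O)c4c(OCc5ccccc5)cc(OCc5ccccc5)cc4o3)cc1 | intermediate
23 | 4-(benzyloxy)phenylboronic acid | OB(O)c1ccc(OCc2ccccc2)cc1 | starting material
24 | 5,7-bis(benzyloxy)-2-[4-({(2S)-2-[4-(benzyloxy)phenyl]-5,7-dimethoxy-4-oxo-3,4-dihydro-2H-chromen-6-yl}oxy)phenyl]-4H-chromen-4-one | COc1cc2c(c(OC)c1Oc1ccc(-c3cc(=O)c4c(OCc5ccccc5)cc(OCc5ccccc5)cc4o3)cc1)C(=O)C[C@@H](c1ccc(OCc3ccccc3)cc1)O2 | intermediate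
25 | 5,7-dihydroxy-2-[4-({(2S)-5-hydroxy-2-(4-hydroxyphenyl)-7-methoxy-4-oxo-3,4-dihydro-2H-chromen-6-yl}oxy)phenyl]-4H-chromen-4-one (CNP0269971.1) | COc1cc2c(c(O)c1Oc1ccc(-c3cc(=O)c4c(O)cc(O)cc4o3)cc1)C(=O)C[C@@H](c1ccc(O)cc1)O2 | target

**Total step count:** 12.
**Longest linear sequence:** 10 (steps 1–3, then 6–12). Steps 4 and 5 form the second branch.

**Steps most likely to fail**

1. **Step 6.**
   - What may go wrong: the aryl anion may be protonated before the acyl shift, so that only O-arylation occurs. The propiolate may lose CO2 at the reaction temperature. The intermediate phenoxide may be arylated by a second aryne, or it may close in the five-membered mode.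
   - Fallback (known chemistry only): it sets out from 12 and 1 and returns at 15. Copper-catalysed protodecarboxylation of 12 (CuCl, Et3N, MeCN, 60 °C) gives 4-(4-ethynylphenoxy)-3,5-dimethoxybenzaldehyde F1. Iodination of 1 with NIS ortho to the hydroxyl group gives 3,5-bis(benzyloxy)-2-iodophenol F2, which is freed from any para isomer by chromatography. Palladium-catalysed carbonylative Sonogashira coupling with ring closure of F1 and F2 (PdCl2(dppf), CO, Et2NH, 60–120 °C) passes through ynone 14. The secondary amine adds to the ynone first and is then displaced by the phenol, so only the six-membered ring closes, giving 15.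

2. **Step 11.**
   - What may go wrong: insertion into the electron-rich, peri-substituted chromone may be slow. The electron-rich boronic acid may protodeboronate faster than it transmetalates. Facial selectivity may be insufficient or inverted.
   - Fallback: it sets out from 20 and returns at 24. Claisen–Schmidt condensation of 20 with commercial 4-(benzyloxy)benzaldehyde (KOH, EtOH/THF, rt) gives the (E)-2'-hydroxychalcone F3. NaOAc in refluxing EtOH closes it by oxa-Michael addition to the racemic flavanone F4; the methoxy group flanking the ketone biases the equilibrium toward the closed form. Preparative chromatography on a polysaccharide chiral stationary phase delivers 24. The unwanted (R)-flavanone F5 is returned to the F3/F4 equilibrium with base and recycled.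

3. **Step 12.**
   - What may go wrong: the chelated methyl ether may be cleaved incompletely, the 7-methyl ether may be attacked, or the Lewis acid may open the flavanone ring and erode the configuration at C2.
   - Fallback: it sets out from 22 and returns at 25, and it moves all Lewis-acid chemistry ahead of the stereocentre. MgI2 etherate (toluene/Et2O, 60–80 °C) removes only the two ethers peri to a carbonyl, giving 7-(benzyloxy)-5-hydroxy-2-{4-[(5-hydroxy-7-methoxy-4-oxo-4H-chromen-6-yl)oxy]phenyl}-4H-chromen-4-one F6. The conjugate addition of step 11, which tolerates free chelated phenols and should benefit from the hydrogen-bond-activated carbonyl, gives the (2S)-flavanone bis(benzyl ether) F7. Neutral hydrogenolysis (H2, Pd/C, EtOAc/THF, rt) then gives 25.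

**Further compounds**
F1 | step 6 | 4-(4-ethynylphenoxy)-3,5-dimethoxybenzaldehyde | C#Cc1ccc(Oc2c(OC)cc(C=O)cc2OC)cc1
F2 | step 6 | 3,5-bis(benzyloxy)-2-iodophenol | Oc1cc(OCc2ccccc2)cc(OCc2ccccc2)c1I
F3 | step 11 | 5,7-bis(benzyloxy)-2-[4-(3-{(E)-3-[4-(benzyloxy)phenyl]acryloyl}-4-hydroxy-2,6-dimethoxyphenoxy)phenyl]-4H-chromen-4-one | O=C(/C=C/c1ccc(OCc2ccccc2)cc1)c1c(O)cc(OC)c(Oc2ccc(-c3cc(=O)c4c(OCc5ccccc5)cc(OCc5ccccc5)cc4o3)cc2)c1OC
F4 | step 11 | racemic 5,7-bis(benzyloxy)-2-[4-({2-[4-(benzyloxy)phenyl]-5,7-dimethoxy-4-oxo-3,4-dihydro-2H-chromen-6-yl}oxy)phenyl]-4H-chromen-4-one | COc1cc2c(c(OC)c1Oc1ccc(-c3cc(=O)c4c(OCc5ccccc5)cc(OCc5ccccc5)cc4o3)cc1)C(=O)CC(c1ccc(OCc3ccccc3)cc1)O2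
F5 | step 11 | (2R)-enantiomer of 24 | COc1cc2c(c(OC)c1Oc1ccc(-c3cc(=O)c4c(OCc5ccccc5)cc(OCc5ccccc5)cc4o3)cc1)C(=O)C[C@H](c1ccc(OCc3ccccc3)cc1)O2
F6 | step 12 | 7-(benzyloxy)-5-hydroxy-2-{4-[(5-hydroxy-7-methoxy-4-oxo-4H-chromen-6-yl)oxy]phenyl}-4H-chromen-4-one | COc1cc2occc(=O)c2c(O)c1Oc1ccc(-c3cc(=O)c4c(O)cc(OCc5ccccc5)cc4o3)cc1
F7 | step 12 | 7-(benzyloxy)-2-[4-({(2S)-2-[4-(benzyloxy)phenyl]-5-hydroxy-7-methoxy-4-oxo-3,4-dihydro-2H-chromen-6-yl}oxy)phenyl]-5-hydroxy-4H-chromen-4-one | COc1cc2c(c(O)c1Oc1ccc(-c3cc(=O)c4c(O)cc(OCc5ccccc5)cc4o3)cc1)C(=O)C[C@@H](c1ccc(OCc3ccccc3)cc1)O2
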